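**Strategy**

Ring B is disconnected at C1'–C2' and C5'–C6'. Its cyclohexene core, with the gem-dimethyl group on C1', the methyl on C5' and the side-chain carbon on C6', is the [4+2] adduct of (E)-penta-1,3-diene 1 and mesityl oxide 2. One enantioselective endo Diels–Alder reaction closes ring B and sets C6' plus a cis C5' relay centre in ketone 3; the C5' hydrogen later directs the alkene shift and the C3' oxygen trans to C7'. Both precursors are commercial and need no preparation. The acetyl group then becomes the C7'=C8' alkenyl metal for a cross-coupling, and a final olefination joins ring B to a C25 aldehyde built from α-ionone and the C10 dialdehyde.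

Key step: step 1

Assumption: one enantiomer of the oxazaborolidinium catalyst leaves open the enone face leading to 3; its sense of induction with a β,β-disubstituted enone is untested, and the enantiomer is chosen by trial.

Labels: carotenoid numbering; primed atoms belong to ring B (the hydroxylated ring), unprimed atoms to ring A; the upper face of ring B is the face that carries the C5' and C6' hydrogens in 3.

**Route**

Step 1
Reactants: 1 (E)-penta-1,3-diene; 2 mesityl oxide
Product: 3 1-[(1R,2R)-2,6,6-trimethylcyclohex-3-en-1-yl]ethanone (cis)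
Conditions: 1-(2-methylphenyl)-3,3-diphenyltetrahydro-1H,3H-pyrrolo[1,2-c][1,3,2]oxazaborole (20 mol%; the enantiomer that gives the (1R,2R)-ketone), AlBr3 (16 mol%), 1 (4 equiv), CH2Cl2, −40 °C; Et3N, pH 7 buffer
Reagents that add atoms: none
Why: Proposed new method: the AlBr3-activated oxazaborolidinium ion binds the carbonyl oxygen of 2 and lowers the enone LUMO, and the diene then adds in a concerted, asynchronous, suprafacial [4+2] cycloaddition in which its CH2 terminus bonds to the β-carbon (C1'–C2') and its methyl-bearing terminus to the α-carbon (C5'–C6'). The closest known reactions are the AlCl3-promoted racemic cycloaddition of these same two components and oxazaborolidinium-catalysed Diels–Alder reactions of enones that lack the second β-substituent. Ring B closes in a single intermolecular [4+2] annulation that makes both ring bonds at once. C6' is controlled by the catalyst, whose aryl group shields one face of the bound enone, and C5' by the endo transition state (acetyl under the diene), which puts the C5' methyl cis to the acetyl group. The step needs ortho regioselectivity, secured by the large HOMO coefficient at the unsubstituted diene terminus and the large LUMO coefficient at the β-carbon, together with endo selectivity and enone face selectivity. Low temperature and a buffered work-up keep the kinetic cis adduct from epimerising at C6'.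

Step 2
Reactants: 3 1-[(1R,2R)-2,6,6-trimethylcyclohex-3-en-1-yl]ethanone
Product: 5 (3R,4R)-4-ethynyl-3,5,5-trimethylcyclohex-1-ene, via enol phosphate 4 (not isolated)
Conditions: LiN(i-Pr)2 (1.1 equiv), THF, −78 °C (3 added to base); ClP(O)(OEt)2, −78 °C → 23 °C; LiN(i-Pr)2 (2.3 equiv), −78 °C → 23 °C; NH4Cl aq
Reagents that add atoms: none
Why: Kinetic deprotonation of the methyl group (the hindered C6' hydrogen is left alone, so both centres survive), O-phosphorylation and base-induced β-elimination of diethyl phosphate convert the methyl ketone into the terminal alkyne (enol phosphate elimination); no new stereocentre.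

Step 3
Reactants: 5 (3R,4R)-4-ethynyl-3,5,5-trimethylcyclohex-1-ene
Product: 6 (1S,2S,3S,4R)-2-bromo-4-ethynyl-3,5,5-trimethylcyclohexyl acetate
Conditions: NBS (1.1 equiv), NaOAc (2 equiv), AcOH, 15 °C, dark
Reagents that add atoms: N-bromosuccinimide, O=C1CCC(=O)N1Br; acetic acid, CC(=O)O
Why: Alkene bromoacetoxylation (cohalogenation): in the favoured half-chair (C5' methyl pseudoequatorial, slim ethynyl group axial below, one C1' methyl axial above) the bromonium ion should form on the lower face, anti to that axial methyl, and acetic acid opens it trans-diaxially (Fürst–Plattner rule) at C3' from above, which sets C3'–O trans to C7' and leaves bromine on C4' anti to the C5' hydrogen.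

Step 4
Reactants: 6 (1S,2S,3S,4R)-2-bromo-4-ethynyl-3,5,5-trimethylcyclohexyl acetate
Product: 8 (1S,4R)-4-ethynyl-3,5,5-trimethylcyclohex-2-en-1-ol, via allylic acetate 7 (not isolated)
Conditions: DBU (3 equiv), PhMe, 90 °C; then K2CO3 (0.5 equiv), MeOH, 23 °C
Reagents that add atoms: none
Why: E2 elimination needs an anti-periplanar hydrogen, and the only one trans-diaxial to the C4' bromine is the C5' hydrogen set in step 1, so the alkene should form only at C4'=C5'; methanolysis (transesterification) of the acetate then frees the C3' alcohol without touching its configuration.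

Step 5
Reactants: 9 but-2-yn-1-ol
Product: 11 (E)-3-iodobut-2-en-1-ol, via alkenylzirconocene 10 (not isolated)
Conditions: Cp2Zr(H)Cl (2.3 equiv), THF, 23 → 40 °C; I2 (1.2 equiv), 0 °C
Reagents that add atoms: iodine, II
Why: Syn hydrozirconation (one hydride equivalent is spent on the hydroxyl) places zirconium on the less hindered, methyl-bearing alkyne carbon, and iodinolysis of the C–Zr bond with retention gives the E iodide (hydrozirconation–iodination).

Step 6
Reactants: 11 (E)-3-iodobut-2-en-1-ol
Product: 12 (E)-1-bromo-3-iodobut-2-ene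
Conditions: PBr3 (0.4 equiv), Et2O, 0 °C, dark
Reagents that add atoms: phosphorus tribromide, BrP(Br)Br
Why: SN2 bromination of the primary allylic alcohol through its phosphite ester; the alkenyl iodide is inert and the alkene geometry is untouched.

Step 7
Reactants: 12 (E)-1-bromo-3-iodobut-2-ene
Product: 13 diethyl [(2E)-3-iodobut-2-en-1-yl]phosphonate
Conditions: P(OEt)3 (3 equiv), neat, 110 °C, dark
Reagents that add atoms: triethyl phosphite, CCOP(OCC)OCC
Why: Michaelis–Arbuzov reaction of the allylic bromide; an alkenyl iodide does not react with a phosphite without a metal catalyst.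

Step 8
Reactants: 8 (1S,4R)-4-ethynyl-3,5,5-trimethylcyclohex-2-en-1-ol; 13 diethyl [(2E)-3-iodobut-2-en-1-yl]phosphonate
Product: 16 diethyl {(2E,4E)-5-[(1S,4S)-4-hydroxy-2,6,6-trimethylcyclohex-2-en-1-yl]-3-methylpenta-2,4-dien-1-yl}phosphonate, via alkenylzirconocene 14 (not isolated), via alkenylzinc chloride 15 (not isolated)
Conditions: Cp2Zr(H)Cl (2.2 equiv), THF, 23 °C, dark; ZnCl2 (1.2 equiv); 13, Pd(PPh3)4 (5 mol%), 23 °C
Reagents that add atoms: none
Why: Syn hydrozirconation of the terminal alkyne (one hydride equivalent is spent on the hydroxyl) puts the metal on C8' with E geometry, and transmetalation to zinc followed by Negishi coupling with the alkenyl iodide forms C8'–C9' with retention at both alkenes.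

Step 9
Reactants: 17 racemic α-ionone
Product: 18 (S)-α-ionone, (3E)-4-[(1S)-2,6,6-trimethylcyclohex-2-en-1-yl]but-3-en-2-one
Conditions: preparative SFC, amylose tris(3,5-dimethylphenylcarbamate) phase, CO2/i-PrOH
Reagents that add atoms: none
Why: Resolution by chromatography on a polysaccharide chiral stationary phase separates the two enantiomers of the enone without chemical change; the (S) fraction supplies C6.

Step 10
Reactants: 18 (S)-α-ionone
Product: 19 (1E)-3-methyl-1-[(1S)-2,6,6-trimethylcyclohex-2-en-1-yl]penta-1,4-dien-3-ol (mixture of C-3 epimers)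
Conditions: CH2=CHMgBr (1.3 equiv), THF, −20 → 0 °C; NH4Cl aq
Reagents that add atoms: vinylmagnesium bromide, C=C[Mg]Br
Why: 1,2-Grignard addition to the enone carbonyl; the new carbinol centre forms unselectively and is destroyed in step 11.

Step 11
Reactants: 19 (1E)-3-methyl-1-[(1S)-2,6,6-trimethylcyclohex-2-en-1-yl]penta-1,4-dien-3-ol
Product: 20 {(2E,4E)-3-methyl-5-[(1S)-2,6,6-trimethylcyclohex-2-en-1-yl]penta-2,4-dien-1-yl}triphenylphosphonium bromide
Conditions: PPh3·HBr (1.05 equiv), MeOH, 23 °C
Reagents that add atoms: triphenylphosphine hydrobromide, [Br-].c1ccc(cc1)[PH+](c1ccccc1)c1ccccc1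
Why: Acid-induced ionisation of the tertiary allylic alcohol and capture of the dienyl cation by the phosphine at its primary terminus C11 (substitution with allylic transposition) should outrun proton loss from C6, as in established C15 salt preparations.

Step 12
Reactants: 20 the C15 phosphonium bromide; 21 (2E,4E,6E)-2,7-dimethylocta-2,4,6-trienedial
Product: 22 (2E,4E,6E,8E,10E,12E)-2,7,11-trimethyl-13-[(1S)-2,6,6-trimethylcyclohex-2-en-1-yl]trideca-2,4,6,8,10,12-hexaenal
Conditions: 21 (3 equiv), NaOMe (1.05 equiv), CH2Cl2/MeOH, 0 → 23 °C; then heptane, 90 °C; crystallisation, dark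
Reagents that add atoms: none
Why: Wittig reaction of the semi-stabilised ylide with one formyl group of the dialdehyde, which is used in excess to suppress double olefination; the new C11=C12 bond is equilibrated thermally to E.

Step 13
Reactants: 16 the ring B C15 phosphonate; 22 the C25 aldehyde
Product: 23 CNP0153224.1, (3'S,6'S,6S)-ε,ε-caroten-3'-ol in the labels used here
Conditions: KOt-Bu (2.2 equiv), THF, −30 °C; 22, −30 → 0 °C; argon, dark
Reagents that add atoms: none
Why: Horner–Wadsworth–Emmons olefination of the allylic phosphonate carbanion (the second equivalent of base holds the hydroxyl as its alkoxide) with the polyene aldehyde forms C11'=C12' with E selectivity and completes the C40 chain without touching C3', C6' or C6.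

**Compound list**

1 | (E)-penta-1,3-diene | C=C/C=C/C | starting material
2 | mesityl oxide (4-methylpent-3-en-2-one) | CC(C)=CC(C)=O | starting material
3 | 1-[(1R,2R)-2,6,6-trimethylcyclohex-3-en-1-yl]ethanone (cis) | CC(=O)[C@@H]1[C@H](C)C=CCC1(C)C | intermediate
4 | diethyl 1-[(1R,2R)-2,6,6-trimethylcyclohex-3-en-1-yl]ethenyl phosphate | C=C(OP(=O)(OCC)OCC)[C@@H]1[C@H](C)C=CCC1(C)C | intermediate (not isolated)
5 | (3R,4R)-4-ethynyl-3,5,5-trimethylcyclohex-1-ene (cis) | C#C[C@@H]1[C@H](C)C=CCC1(C)C | intermediate
6 | (1S,2S,3S,4R)-2-bromo-4-ethynyl-3,5,5-trimethylcyclohexyl acetate | C#C[C@@H]1[C@H](C)[C@H](Br)[C@@H](OC(C)=O)CC1(C)C | intermediate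
7 | (1S,4R)-4-ethynyl-3,5,5-trimethylcyclohex-2-en-1-yl acetate | C#C[C@@H]1C(C)=C[C@@H](OC(C)=O)CC1(C)C | intermediate (not isolated)
8 | (1S,4R)-4-ethynyl-3,5,5-trimethylcyclohex-2-en-1-ol (OH trans to ethynyl) | C#C[C@@H]1C(C)=C[C@@H](O)CC1(C)C | intermediate
9 | but-2-yn-1-ol | CC#CCO | starting material
10 | (E)-alkenylzirconocene chloride from 9, oxygen also bound to zirconocene chloride | Cl[Zr](C1C=CC=C1)(C1C=CC=C1)OC/C=C(\C)[Zr](Cl)(C1C=CC=C1)C1C=CC=C1 | intermediate (not isolated)
11 | (E)-3-iodobut-2-en-1-ol | OC/C=C(\C)I | intermediate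
12 | (E)-1-bromo-3-iodobut-2-ene | BrC/C=C(\C)I | intermediate
13 | diethyl [(2E)-3-iodobut-2-en-1-yl]phosphonate | CCOP(=O)(OCC)C/C=C(\C)I | intermediate
14 | (E)-alkenylzirconocene chloride from 8, oxygen also bound to zirconocene chloride | Cl[Zr](C1C=CC=C1)(C1C=CC=C1)/C=C/[C@@H]1C(C)=C[C@@H](O[Zr](Cl)(C2C=CC=C2)C2C=CC=C2)CC1(C)C | intermediate (not isolated)
15 | (E)-alkenylzinc chloride from 14 | Cl[Zn]/C=C/[C@@H]1C(C)=C[C@@H](O[Zr](Cl)(C2C=CC=C2)C2C=CC=C2)CC1(C)C | intermediate (not isolated)
16 | diethyl {(2E,4E)-5-[(1S,4S)-4-hydroxy-2,6,6-trimethylcyclohex-2-en-1-yl]-3-methylpenta-2,4-dien-1-yl}phosphonate | CCOP(=O)(OCC)C/C=C(C)/C=C/[C@@H]1C(C)=C[C@@H](O)CC1(C)C | intermediate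
17 | racemic α-ionone, (3E)-4-(2,6,6-trimethylcyclohex-2-en-1-yl)but-3-en-2-one | CC1=CCCC(C)(C)C1/C=C/C(C)=O | starting material
18 | (S)-α-ionone | CC1=CCCC(C)(C)[C@@H]1/C=C/C(C)=O | intermediate
19 | (1E)-3-methyl-1-[(1S)-2,6,6-trimethylcyclohex-2-en-1-yl]penta-1,4-dien-3-ol (C-3 epimers) | CC1=CCCC(C)(C)[C@@H]1/C=C/C(C)(O)C=C | intermediate
20 | {(2E,4E)-3-methyl-5-[(1S)-2,6,6-trimethylcyclohex-2-en-1-yl]penta-2,4-dien-1-yl}triphenylphosphonium bromide | CC1=CCCC(C)(C)[C@@H]1/C=C/C(C)=C/C[P+](c2ccccc2)(c2ccccc2)c2ccccc2.[Br-] | intermediate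
21 | (2E,4E,6E)-2,7-dimethylocta-2,4,6-trienedial (C10 dialdehyde) | O=C/C(C)=C/C=C/C=C(C)/C=O | starting material
22 | (6S)-12'-apo-ε-caroten-12'-al, all-E C25 aldehyde | CC1=CCCC(C)(C)[C@@H]1/C=C/C(C)=C/C=C/C(C)=C/C=C/C=C(C)/C=O | intermediate
23 | CNP0153224.1, all-E (3'S,6'S,6S)-ε,ε-caroten-3'-ol | CC1=CCCC(C)(C)[C@@H]1/C=C/C(C)=C/C=C/C(C)=C/C=C/C=C(C)/C=C/C=C(C)/C=C/[C@@H]1C(C)=C[C@@H](O)CC1(C)C | target

**Step count**

Total: 13 steps. Longest linear sequence: 6 steps (steps 1, 2, 3, 4, 8, 13) from 1 and 2.

**Steps most likely to fail**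

Step 1. The chiral Lewis acid may fail to activate the hindered, weakly basic β,β-disubstituted enone, so that conversion stays low while the diene oligomerises. It may also discriminate the enone faces poorly, which would erode enantiomeric purity, and acid-mediated enolisation could erode the cis relationship. The fallback uses known chemistry and sets out from 1 and 2: AlCl3 (0.3 equiv) in CH2Cl2 at 0 °C should promote the achiral endo cycloaddition to racemic cis-1-(2,6,6-trimethylcyclohex-3-en-1-yl)ethanone F1. Preparative chromatography of F1 on a cellulose tris(3,5-dimethylphenylcarbamate) phase would separate the enantiomers, and the (1R,2R) fraction is 3, where the route resumes at step 2.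

Step 3. Bromonium formation on the upper face, or opening of the ion outside the trans-diaxial mode (the attack at C3' runs syn to the axial C1' methyl), would place acetate on C4' and bromine on C3', and elimination would then put the alkene in the wrong position. The fallback sets out from 5 and uses a reaction that needs exactly the upper face: sensitised photooxygenation (O2, tetraphenylporphyrin, visible light, CH2Cl2, 0 °C). This Schenck ene reaction would remove the upper-face C5' hydrogen and deliver oxygen to C3' on the same face, giving (1S,4R)-4-ethynyl-3,5,5-trimethylcyclohex-2-en-1-yl hydroperoxide F2. Reduction with PPh3 gives 8, where the route resumes at step 8.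

Step 4. Proton abstraction at the hindered axial C5' position may be slow, which leaves room for acetoxonium participation at C4' or for acetate loss followed by epoxide closure. The fallback sets out from 6 and makes the epoxide on purpose: K2CO3 in MeOH cleaves the acetate, and the C3' alkoxide displaces the anti C4' bromide to give 3-ethynyl-2,4,4-trimethyl-7-oxabicyclo[4.1.0]heptane F3, with the epoxide oxygen on the upper face. Diethylaluminium 2,2,6,6-tetramethylpiperidide (PhMe, 0 °C) would then effect base-induced syn elimination through the C5' hydrogen on the epoxide face and open F3 to 8, where the route resumes at step 8.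

**Further compounds**

F1 | step 1 | racemic cis-1-(2,6,6-trimethylcyclohex-3-en-1-yl)ethanone | CC(=O)[C@@H]1[C@H](C)C=CCC1(C)C.CC(=O)[C@H]1[C@@H](C)C=CCC1(C)C
F2 | step 3 | (1S,4R)-4-ethynyl-3,5,5-trimethylcyclohex-2-en-1-yl hydroperoxide | C#C[C@@H]1C(C)=C[C@@H](OO)CC1(C)C
F3 | step 4 | 3-ethynyl-2,4,4-trimethyl-7-oxabicyclo[4.1.0]heptane, epoxide oxygen trans to the ethynyl and 2-methyl groups | C#C[C@@H]1[C@H](C)[C@H]2O[C@H]2CC1(C)C
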